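All runs were generated by integration for substances that don't exist; noise was put on by code.

- The trap in this run was the early target: the north-east run read 74 % at 0.625 d but 51 % at 2.00 d, while the isomer of the product climbed from 20 % to 48 %.

| setting | north-east | south-west | flask |
|---|---|---|---|
| substrate | 2 M (fed, over 6.0 h) | 2 M (fed, over 6.0 h) | 2.0 M (fed, over 6.0 h) |
| precatalyst | 70 mM | 100 mM | 140 mM |
| remark | run made earlier; the fed solution adds 0.10 times the starting volume | run made earlier; the fed solution adds 0.10 times the starting volume | the fed solution adds 0.10 times the starting volume |
| time |  |  | 3.0 d |

| run | time / d | target / % | isomer of the product / % |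
|---|---|---|---|
| north-east | 0.625 | 74 | 20 |
| north-east | 1.25 | 58 | 46 |
| north-east | 2.00 | 51 | 48 |
| north-east | 3.00 | 51 | 50 |
| north-east | 4.00 | 49 | 49 |
| south-west | 0.625 | 65 | 30 |
| south-west | 1.25 | 50 | 45 |
| south-west | 2.00 | 48 | 51 |
| south-west | 3.00 | 49 | 49 |
| south-west | 4.00 | 49 | 48 |

(readings scatter by 2 percentage points)

- every charge counts on the volume at the start, and the solution that is fed holds the whole dose

1. the target in the flask at 3.0 d, as a percentage of the substrate charged
2. the isomer of the product in the flask at 3.0 d, as a percentage of the substrate charged

- I froze what stopped moving. From 2.00 d on, the two runs together gave 49.8 % for the plateau share, the isomer of the product as a fraction of target plus isomer, a reading that marks thermodynamic rather than kinetic control.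
- I expected the flask to stand on that plateau, because both runs were level by 2.00 d, earlier than the asked 3.0 d, and the flask held twice the north-east precatalyst.
- From above, target plus isomer could not pass the whole charge, so at that read share I put the upper end of the target at 50.2 % and of the isomer at 49.8 %.
- From below, I took the poorest late total, 97.0 % in the south-west run, which gave 48.7 % target and 48.3 % isomer, each reading good to 2 percentage points.
- The forecast put 49 % target and 49 % isomer, both central values inside my bracket, but its range of 46 % to 52 % on each reached beyond the bracket at both ends, on the ground that “the flask should therefore be well within the plateau”.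
- The flask gave 49.2 % target and 49.2 % isomer of the product at 3.0 d, with 1.64 % of the substrate left.

    substrate ⇌ target (K = 30.0, k = 0.00612 min⁻¹)
    target + catalyst ⇌ isomer of the product + catalyst, rate k2*[catalyst]*[target] forward; the back reaction follows from the equilibrium constant (K = 1.00, k = 0.0295 L mol⁻¹ min⁻¹)
    precatalyst → catalyst (k = 7.36 × 10⁻⁴ min⁻¹)
    catalyst ⇌ dormant form (K = 1.30, k = 6.99 × 10⁻⁴ min⁻¹)

- With all else held, the isomer in this flask moved by 5 points at 25.8 mM of precatalyst, so a repeat should watch that charge. The clock matters too. The neighbour flask, read at 20 h with all amounts held, stood before the 2.00 d at which the runs were level, so my reckoning offered it no plateau. It gave 55.6 % target and 42.2 % isomer, a share of 43.1 %, below the plateau share of 49.8 %, with 41.3 % of the catalyst charge still precatalyst.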